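**Strategy.** The synthesis rests on the bond between C7, the acetoxy-bearing benzylic carbon, and C1 of the 3,4-dimethoxyphenyl ring. In the key step 3,4-dimethoxyphenylmagnesium bromide adds to the (R)-2-aryloxypropanal that carries the complete (Z)-propenylguaiacyl ether, and the magnesium alkoxide is acetylated in the same flask: one operation joins both halves, sets C7 and installs the acetate. The step exploits the 1,2-dioxygen pattern at C7/C8: the aryl ether oxygen on C8 (the methyl-bearing carbon), backed by the ortho-methoxy group of the guaiacyl ring, chelates magnesium with the C7 carbonyl oxygen and steers attack to the threo (7R,8R) isomer. The aldehyde arises from (Z)-isoeugenol and methyl (S)-lactate by Mitsunobu inversion and DIBAL-H reduction.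

Key step: step 4

Remark: neolignan numbering is used (C7 = benzylic CH–OAc, C8 = CH(CH3)–OAr); (Z)-prop-1-enylboronic acid and 3,4-dimethoxyphenylmagnesium bromide (0.5 M in THF) are taken as commercial reagents.

**Step 1**
Reactants: 1 4-bromo-2-methoxyphenol; 2 (Z)-prop-1-enylboronic acid
Product: 3 2-methoxy-4-[(Z)-prop-1-enyl]phenol ((Z)-isoeugenol)
Conditions: Pd(dppf)Cl2 (3 mol%), K2CO3 (3 equiv), 1,4-dioxane/H2O, 80 °C, degassed
Reagents that add atoms: none
Why: Suzuki–Miyaura coupling of an aryl bromide with an alkenylboronic acid; transmetalation and reductive elimination retain the alkene geometry, so the Z-propenyl group should be transferred intact, and the free phenol is tolerated as its phenoxide.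

**Step 2**
Reactants: 3 (Z)-isoeugenol; 4 methyl (S)-lactate
Product: 5 methyl (2R)-2-{2-methoxy-4-[(Z)-prop-1-enyl]phenoxy}propanoate
Conditions: PPh3, DIAD, THF, 0 °C to rt
Reagents that add atoms: none
Why: Mitsunobu etherification; SN2 displacement of the activated secondary hydroxyl by the phenoxide inverts the lactate centre (S to R) and so sets C8 of the target, while the Z-alkene is inert to the reagents.

**Step 3**
Reactants: 5 methyl (2R)-2-{2-methoxy-4-[(Z)-prop-1-enyl]phenoxy}propanoate
Product: 7 (2R)-2-{2-methoxy-4-[(Z)-prop-1-enyl]phenoxy}propanal, via aluminium hemiacetal 6 (not isolated)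
Conditions: DIBAL-H (1.1 equiv), CH2Cl2, −78 °C; MeOH, then aq. Rochelle salt; used crude without chromatography
Reagents that add atoms: none
Why: Partial ester reduction with DIBAL-H; the α-aryloxy group stabilizes the tetrahedral aluminium hemiacetal at −78 °C, so the aldehyde should be released only on work-up, with C8 untouched.

**Step 4**
Reactants: 7 (2R)-2-{2-methoxy-4-[(Z)-prop-1-enyl]phenoxy}propanal; 8 3,4-dimethoxyphenylmagnesium bromide
Product: 10 ligraminol C, via bromomagnesium alkoxide 9 (not isolated)
Conditions: MgBr2·OEt2 (2 equiv), CH2Cl2, −78 °C; 8 (1.3 equiv, 0.5 M in THF), −78 °C; then Et3N, Ac2O (3 equiv), DMAP (cat.), −78 to 0 °C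
Reagents that add atoms: acetic anhydride, CC(=O)OC(C)=O
Why: MgBr2 binds the aldehyde oxygen and the C8 aryl ether oxygen (assisted by the ortho-methoxy oxygen of the guaiacyl ring) in a five-membered Cram chelate that locks the C7–C8 rotamer, and the aryl Grignard reagent then adds to the carbonyl carbon from the face flanked by the C8 hydrogen, anti to the C8 methyl group, which forms the aryl–C7 bond and sets C7 as R beside the existing (R)-C8 (threo, syn). The closest known reaction type is the chelation-controlled 1,2-addition of an organomagnesium reagent to an α-alkoxy aldehyde, followed by MgBr2/amine-promoted acylation of the magnesium alkoxide with an anhydride in the same flask. No ring is closed. The selectivity needed is facial (chelate attack against Felkin–Anh attack, which would give the erythro epimer), and it should be secured by the bidentate guaiacyl ether donor at C8, the non-coordinating bulk solvent and the low temperature, which also protects the enolizable C8 centre from epimerization. Trapping the alkoxide with Ac2O should deliver the acetate directly and avoid handling the acid-labile, electron-rich benzylic alcohol.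

**Compound list**
1 | 4-bromo-2-methoxyphenol | COc1cc(Br)ccc1O | starting material
2 | (Z)-prop-1-enylboronic acid | C/C=C\B(O)O | starting material
3 | 2-methoxy-4-[(Z)-prop-1-enyl]phenol ((Z)-isoeugenol) | C/C=C\c1ccc(O)c(OC)c1 | intermediate
4 | methyl (S)-lactate (methyl (2S)-2-hydroxypropanoate) | C[C@H](O)C(=O)OC | starting material
5 | methyl (2R)-2-{2-methoxy-4-[(Z)-prop-1-enyl]phenoxy}propanoate | C/C=C\c1ccc(O[C@H](C)C(=O)OC)c(OC)c1 | intermediate
6 | diisobutylaluminium hemiacetal of 5 ((2R)-1-methoxy-2-aryloxypropoxide on Al(iBu)2, both epimers at the acetal carbon) | C/C=C\c1ccc(O[C@H](C)C(OC)O[Al](CC(C)C)CC(C)C)c(OC)c1 | intermediate (not isolated)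
7 | (2R)-2-{2-methoxy-4-[(Z)-prop-1-enyl]phenoxy}propanal | C/C=C\c1ccc(O[C@H](C)C=O)c(OC)c1 | intermediate
8 | 3,4-dimethoxyphenylmagnesium bromide | COc1ccc([Mg]Br)cc1OC | starting material
9 | bromomagnesium (1R,2R)-1-(3,4-dimethoxyphenyl)-2-{2-methoxy-4-[(Z)-prop-1-enyl]phenoxy}propan-1-olate | C/C=C\c1ccc(O[C@H](C)[C@H](O[Mg]Br)c2ccc(OC)c(OC)c2)c(OC)c1 | intermediate (not isolated)
10 | ligraminol C, (1R,2R)-1-(3,4-dimethoxyphenyl)-2-{2-methoxy-4-[(Z)-prop-1-enyl]phenoxy}propyl acetate | C/C=C\c1ccc(O[C@H](C)[C@H](OC(C)=O)c2ccc(OC)c(OC)c2)c(OC)c1 | target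

**Total step count:** 4
**Longest linear sequence:** 4 steps (1 → 3 → 5 → 7 → 10)

**Steps most likely to fail**

1. Step 4. Facial selectivity may be poor if non-chelated (Felkin–Anh) addition competes, and the basic reagent may epimerize the α-aryloxy aldehyde. Fallback: the aryl–C7 bond would be made at the ketone level, setting out from ester 5. Treatment with Me(MeO)NH·HCl and iPrMgCl (THF, −20 °C) should give the Weinreb amide (2R)-N-methoxy-N-methyl-2-{2-methoxy-4-[(Z)-prop-1-enyl]phenoxy}propanamide F1. Addition of 8 (THF, 0 °C) should give the ketone (2R)-1-(3,4-dimethoxyphenyl)-2-{2-methoxy-4-[(Z)-prop-1-enyl]phenoxy}propan-1-one F2. Non-chelating Felkin–Anh reduction with K-Selectride (THF, −78 °C) should then give the threo alcohol (1R,2R)-1-(3,4-dimethoxyphenyl)-2-{2-methoxy-4-[(Z)-prop-1-enyl]phenoxy}propan-1-ol F3. Acetylation (Ac2O, pyridine, DMAP, CH2Cl2, 0 °C) comes back to the route at 10.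

2. Step 3. Over-reduction to the primary alcohol and epimerization of the aldehyde during work-up are the likely failure modes. Fallback: setting out from 5, full reduction with LiBH4 (THF, 0 °C) should give the primary alcohol (2R)-2-{2-methoxy-4-[(Z)-prop-1-enyl]phenoxy}propan-1-ol F4. Buffered Dess–Martin oxidation (DMP, NaHCO3, CH2Cl2, 0 °C) comes back to the route at 7, used crude.

3. Step 1. Partial Z-to-E isomerization of the propenyl group and protodeboronation of the alkenylboronic acid may occur during the coupling. Fallback: setting out from 1, Sonogashira coupling with propyne (Pd(PPh3)2Cl2, CuI, Et3N, THF, 60 °C, sealed vessel) should give the aryl alkyne 2-methoxy-4-(prop-1-ynyl)phenol F5. Lindlar semihydrogenation (H2, Pd/CaCO3–Pb, quinoline, EtOAc, rt) sets the Z-alkene by syn addition of hydrogen and comes back to the route at 3.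

**Further compounds**
F1 | step 4 | (2R)-N-methoxy-N-methyl-2-{2-methoxy-4-[(Z)-prop-1-enyl]phenoxy}propanamide | C/C=C\c1ccc(O[C@H](C)C(=O)N(C)OC)c(OC)c1
F2 | step 4 | (2R)-1-(3,4-dimethoxyphenyl)-2-{2-methoxy-4-[(Z)-prop-1-enyl]phenoxy}propan-1-one | C/C=C\c1ccc(O[C@H](C)C(=O)c2ccc(OC)c(OC)c2)c(OC)c1
F3 | step 4 | (1R,2R)-1-(3,4-dimethoxyphenyl)-2-{2-methoxy-4-[(Z)-prop-1-enyl]phenoxy}propan-1-ol | C/C=C\c1ccc(O[C@H](C)[C@H](O)c2ccc(OC)c(OC)c2)c(OC)c1
F4 | step 3 | (2R)-2-{2-methoxy-4-[(Z)-prop-1-enyl]phenoxy}propan-1-ol | C/C=C\c1ccc(O[C@H](C)CO)c(OC)c1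
F5 | step 1 | 2-methoxy-4-(prop-1-ynyl)phenol | CC#Cc1ccc(O)c(OC)c1
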